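**Retrosynthetic overview**

- Disconnect the C2–aryl bond: the (2R)-flavanone comes from 7‑hydroxychromone and a chromenyl boronic acid by an enantioselective, dearomatising Pd(II)/PyOx conjugate arylation. This is the last step, it sets the only stereocentre, and no protecting groups are used.
- The boronic acid comes from the aryl bromide (Br–Li exchange, borate).
- The 2,2‑dimethylchromene ring comes from the C2v‑symmetric 4‑bromo‑2,6‑diprenylphenol by DDQ oxidative cyclisation. There is only one OH, so only one of the two equivalent prenyl groups can cyclise.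
- The diprenylphenol comes from 4‑bromophenol and two equivalents of prenyl bromide (ortho C‑alkylation of the phenoxide).
- Ring order: the A ring and pyranone are bought intact as the chromone; the chromene pyran ring is formed in step 2; the pyranone is de‑aromatised to the flavanone C ring in step 4.

Assumption: 7‑hydroxy‑4H‑chromen‑4‑one and (S)‑t‑BuPyOx are purchased. The target's stereocentre is 2R (the antipode of natural 2S flavanones).

**Route**

Step 1
Reactants: 1, 4‑bromophenol; 2, prenyl bromide (1‑bromo‑3‑methylbut‑2‑ene, 2.3 equiv)
Product: 3, 4‑bromo‑2,6‑bis(3‑methylbut‑2‑en‑1‑yl)phenol (achiral, C2v‑symmetric)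
Conditions: NaH (2.4 equiv) and 2 (2.3 equiv), each added in two portions, toluene, 0 °C → rt, 24 h; aq NH4Cl
Reagents that add atoms: prenyl bromide, CC(C)=CCBr (two C5 units)
Why: Ortho‑selective C‑alkylation of a sodium phenoxide tight ion pair in a non‑polar solvent (para position blocked by Br, SN2 at the primary allylic carbon gives the linear prenyl group), repeated in the same pot at the second ortho position; the O‑prenyl ether and mono‑prenyl phenol are separable by‑products.

Step 2
Reactants: 3, 4‑bromo‑2,6‑diprenylphenol
Product: 4, 6‑bromo‑2,2‑dimethyl‑8‑(3‑methylbut‑2‑en‑1‑yl)‑2H‑chromene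
Conditions: DDQ (1.1 equiv), PhH, 60–80 °C, 2 h
Reagents that add atoms: none
Why: DDQ oxidative cyclisation of an o‑prenylphenol (hydride abstraction from the benzylic/allylic CH2 gives an o‑quinone methide, which closes by oxa‑6π electrocyclisation); the two prenyl groups are equivalent and only one OH is present, so the symmetry is broken exactly once and the second prenyl group, now on an aryl ether, is left alone.

Step 3
Reactants: 4, the bromochromene
Product: 5, [2,2‑dimethyl‑8‑(3‑methylbut‑2‑en‑1‑yl)‑2H‑chromen‑6‑yl]boronic acid
Conditions: n‑BuLi (1.1 equiv), THF, −78 °C, 20 min; B(OiPr)3 (1.5 equiv), −78 °C → rt; sat. aq NH4Cl (pH 5–6)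
Reagents that add atoms: triisopropyl borate, CC(C)OB(OC(C)C)OC(C)C (boron); water, O (the two OH oxygens on hydrolysis)
Why: Bromine–lithium exchange, borate trapping and hydrolysis; 4 has no acidic or electrophilic sites at −78 °C, and the near‑neutral work‑up spares the prenyl and chromene alkenes.

Step 4
Reactants: 5, the boronic acid (1.5 equiv); 6, 7‑hydroxy‑4H‑chromen‑4‑one (1.0 equiv)
Product: 7, ent‑abyssinone III, (2R)‑7‑hydroxy‑2‑[2,2‑dimethyl‑8‑(3‑methylbut‑2‑en‑1‑yl)‑2H‑chromen‑6‑yl]‑2,3‑dihydro‑4H‑chromen‑4‑one
Conditions: Pd(OCOCF3)2 (5 mol %), (S)‑t‑BuPyOx (6 mol %; CC(C)(C)[C@H]1COC(=N1)c1ccccn1), NH4PF6 (30 mol %), H2O (5 equiv), ClCH2CH2Cl, 60 °C, 24 h, air; neutral work‑up, no base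
Reagents that add atoms: none (the new C3–H comes from water)
Why: Pd(II)/pyridine‑oxazoline enantioselective conjugate addition of an arylboronic acid to a chromone (transmetalation, enantio‑determining insertion of C2=C3 into Ar–Pd, protonolysis of the Pd enolate) breaks the γ‑pyrone aromaticity and sets C2; the (S)‑ligand should deliver the aryl group to the C2 Si face to give 2R (assigned by analogy with the sense reported for cyclic enones, to be confirmed by chiral HPLC/CD), and the base‑free medium leaves the 7‑OH neutral and avoids retro‑oxa‑Michael racemisation.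

**Compound list**

1 | 4‑bromophenol | Oc1ccc(Br)cc1 | starting material
2 | prenyl bromide | CC(C)=CCBr | starting material
3 | 4‑bromo‑2,6‑bis(3‑methylbut‑2‑en‑1‑yl)phenol | CC(C)=CCc1cc(Br)cc(CC=C(C)C)c1O | intermediate
4 | 6‑bromo‑2,2‑dimethyl‑8‑(3‑methylbut‑2‑en‑1‑yl)‑2H‑chromene | CC(C)=CCc1cc(Br)cc2c1OC(C)(C)C=C2 | intermediate
5 | [2,2‑dimethyl‑8‑(3‑methylbut‑2‑en‑1‑yl)‑2H‑chromen‑6‑yl]boronic acid | CC(C)=CCc1cc(B(O)O)cc2c1OC(C)(C)C=C2 | intermediate
6 | 7‑hydroxy‑4H‑chromen‑4‑one | O=c1ccoc2cc(O)ccc12 | starting material
7 | ent‑abyssinone III, (2R) | CC(C)=CCc1cc([C@H]2CC(=O)c3ccc(O)cc3O2)cc2c1OC(C)(C)C=C2 | target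

**Totals**

Total steps: 4. Longest linear sequence: 4 (1 → 3 → 4 → 5 → 7).

**Steps most likely to fail**

1. Step 4 (key arylation). Risks: the free 7‑OH lowers the chromone's electrophilicity and its solubility in DCE; the electron‑rich boronic acid may protodeboronate; Pd(II) may engage the prenyl or chromene alkenes; the ee or the sense of induction may differ from precedent (the (R)‑ligand is equally accessible if the sense is reversed).
 Fallback: abandon the arylation and build the C ring by cyclisation. Convert 4 to the aldehyde (n‑BuLi, DMF), run a Claisen–Schmidt condensation with 2‑hydroxy‑4‑(methoxymethoxy)acetophenone, close the 2'‑hydroxychalcone by oxa‑Michael addition (NaOAc, EtOH), remove the MOM group with mild acid, and obtain the 2R enantiomer by preparative chiral HPLC.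

2. Step 1 (double ortho C‑prenylation). Risks: competing O‑alkylation, mono/di mixtures, and a modest yield (about 30–40% expected).
 Fallback: install the prenyl groups by halogen–metal chemistry. Make 4‑bromo‑2,6‑diiodophenol (NIS), protect as the MOM ether, carry out two iodine‑selective I/Mg exchanges (i‑PrMgCl·LiCl, −40 °C) each followed by Cu‑mediated coupling with prenyl bromide, then remove the MOM group to reach 3.

3. Step 2 (DDQ cyclisation of a bromo‑deactivated phenol). Risks: sluggish hydride abstraction and competing oxidation at the second prenyl CH2.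
 Fallback: form the chromene by annulation instead of oxidation. Stop step 1 at 4‑bromo‑2‑prenylphenol and condense its free ortho position with 3‑methylbut‑2‑enal (PhB(OH)2, AcOH, toluene, reflux, Dean–Stark) to give 4 directly by condensation and oxa‑6π closure.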